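- The easy step in this flask is the crossing of Jb into the first phase, where Ja waits.

Ja 0.50 mM; Jb 0.600 mM; time 30 s; volume of the second phase over the first 2.0

    Jc ⇌ Jb, rate k1*([Jc] - [Jb]/K1) per volume of the first phase (K1 = 1.2, k1 = 0.387 s⁻¹)
    Ja + Jc → Je (k2 = 38.4 M⁻¹ s⁻¹)
    Jc + Je → Jf (k3 = 58.0 M⁻¹ s⁻¹)
    Jc ⇌ Jd (K4 = 3.7, k4 = 0.0290 s⁻¹)

- in the second phase: Jb; everything else is in the first
- charges count per volume of the first phase; a concentration in a rate is the amount of a species over the volume of its own phase; every rate counts per litre of the first phase
- run time (flask): 30 s

- the Je standing at 30 s, as a percentage of the Ja charged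
- part of the Ja charged that has reacted at 30 s

- Two numbers seem not to fit. The flask holds 0.600 mM of Jb against 0.50 mM of Ja, so there is more reagent than substrate, and if the charge stood as Jc, 49.9% of Ja would react in 30 s. I end well below that.
- The crossing has a half-life of 1.26 s, short against the run, so I take the partition as standing. The charge then divides by one plus the partition ratio times the volume ratio, which leaves Jc at a level cP of 0.176 mM.
- Jd also draws on Jc. With that step at equilibrium too, the divisor grows by 3.7 and the level cD is 0.0845 mM. Its relaxation half-life of 18.8 s is shorter than the run but not short against it, so once the crossing has stood I let Jc travel from cP towards cD.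
- I freeze Jc at the mean of these two levels, the working level c̄ of the reaction phase, 0.130 mM. This clears the puzzle, since Ja meets c̄, not the charge.
- With Jc frozen, Ja decays by a pseudo-first-order law with constant k′, the product of the step's rate constant and c̄, here 0.00501 s⁻¹. I reckon 14.0% reacted. Treating Je as the middle of a consecutive pair gives 12.5% standing.
- The forecast gives 12.5% of Je and 14.1% reacted, on the ground that Jb “equilibrates with the first phase within a few seconds”.
- The simulation gives 12.5% of Je and 14.1% reacted.
- In this flask Jc reads 0.134 mM at 3.00 s, 0.140 mM at 15.0 s and 0.117 mM at 30.0 s, readings on either side of c̄. Je stands at 12.5% through two things acting together, the time allowed and the fall of Jb to 50.5% of its own charge. With Jb kept from running down, Je reaches 17.6% at the asked time, which is a part of the story, and a tenfold time gives 29.2%.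
- A neighbour flask charged with 0.85 mM of Ja keeps c̄, since Ja does not enter it, so I again reckon 14.0% reacted. The computed value there is 13.3%.

(The constants are made up, and the outcome is calculated.)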